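The hydroazulene core is cut at two bonds of the ring-fusion carbon C5 (daucane numbering), C5–C1 and C5–C6. This works because C1 and C6–C10 of the seven-membered ring, with the methyl on C8 and the oxygen on C9, are the six carbons of a 3-oxy-4-methylphenyl ring. C5 lies next to oxygenated C4 and can therefore be a ketocarbene. One intramolecular Buchner reaction of a 1-diazo-4-arylbutan-2-one closes the cyclopentane, expands the arene to the seven-membered ring and sets C5. The aryl oxygen is carried as a TBS ether, so C9 emerges as a silyl enol ether that fluoride unmasks without acid.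

Key step: step 5

Numbering and faces: C1 is the quaternary ring-fusion carbon (CH3), C2 and C3 are the cyclopentane CH2 groups, C4 is the carbinol carbon (isopropyl) and C5 is the ring-fusion CH. C6 is CHOH, C7 is =CH, C8 is =C(CH3), C9 is C=O and C10 is CH2. The "upper face" is the face that carries H5; the "lower face" is the opposite one.
Assumption: the sense of induction of the copper bis(oxazoline) catalyst cannot be predicted for this substrate. The (S,S) ligand is written, and its mirror image is used if it favours the (8aS)-azulenone.
Remark: C8 forms as a mixture of epimers in 11–13 and 17–20 and is drawn without configuration. It becomes sp2 again in 21.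

Step 1
Reactants: 1 3-hydroxy-4-methylbenzaldehyde; 2 malonic acid
Product: 3 (E)-3-(3-hydroxy-4-methylphenyl)prop-2-enoic acid
Conditions: pyridine, piperidine (cat.), 100 °C
Reagents that add atoms: none
Why: Knoevenagel–Doebner condensation, in which the arylidene malonic acid loses CO2 in hot pyridine to give the (E)-cinnamic acid and a free phenol is tolerated.

Step 2
Reactants: 3 (E)-3-(3-hydroxy-4-methylphenyl)prop-2-enoic acid
Product: 4 3-(3-hydroxy-4-methylphenyl)propanoic acid
Conditions: H2 (1 atm), 10% Pd/C, MeOH, rt
Reagents that add atoms: none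
Why: Catalytic hydrogenation of a cinnamic acid double bond is fast at 1 atm and leaves the arene untouched.

Step 3
Reactants: 4 3-(3-hydroxy-4-methylphenyl)propanoic acid
Product: 5 tert-butyldimethylsilyl 3-[3-(tert-butyldimethylsilyloxy)-4-methylphenyl]propanoate
Conditions: TBSCl (2.5 equiv), imidazole, DMF, rt
Reagents that add atoms: tert-butyldimethylsilyl chloride CC(C)(C)[Si](C)(C)Cl
Why: Imidazole-promoted silylation caps both the phenol and the acid, and the silyl ester is the form from which the acid chloride can be made under neutral conditions in step 4.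

Step 4
Reactants: 5 tert-butyldimethylsilyl 3-[3-(tert-butyldimethylsilyloxy)-4-methylphenyl]propanoate
Product: 7 1-diazo-4-[3-(tert-butyldimethylsilyloxy)-4-methylphenyl]butan-2-one, via acid chloride 6 (not isolated)
Conditions: (COCl)2, DMF (cat.), CH2Cl2, 0 °C to rt; concentrate; CH2N2 (excess), Et2O, 0 °C
Reagents that add atoms: oxalyl chloride ClC(=O)C(Cl)=O (chlorine of 6); diazomethane C=[N+]=[N-]
Why: The chloroiminium salt from (COCl)2 and DMF converts a silyl ester directly into the acid chloride with loss of TBSCl, so no strong acid touches the aryl silyl ether, and C-acylation of excess diazomethane (first stage of the Arndt–Eistert sequence) gives the diazoketone while a second equivalent takes up HCl.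

Step 5
Reactants: 7 1-diazo-4-[3-(tert-butyldimethylsilyloxy)-4-methylphenyl]butan-2-one
Product: 9 (8aR)-5-(tert-butyldimethylsilyloxy)-6-methyl-3,8a-dihydroazulen-1(2H)-one, via norcaradiene 8 (not isolated)
Conditions: Cu(MeCN)4PF6 (5 mol %), (S,S)-Ph-box [2,2'-(propane-2,2-diyl)bis((4S)-4-phenyl-4,5-dihydrooxazole), 6 mol %], NaB[3,5-(CF3)2C6H3]4 (6 mol %), CH2Cl2, reflux, slow addition of 7; filtration through neutral alumina, used at once
Reagents that add atoms: none
Why: Loss of N2 from 7 at the monovalent copper centre gives an electrophilic copper carbene at C5, which adds across the C1–C6 bond of the arene to give norcaradiene 8, and 8 opens by a thermally allowed disrotatory six-electron electrocyclic reaction that cleaves C1–C6 and leaves cycloheptatriene 9. This is the intramolecular Buchner reaction of 1-diazo-4-arylbutan-2-ones, known with Rh2(OAc)4 and, in enantioselective form, with copper bis(oxazoline) catalysts. The cyclopentanone ring (C1–C5) closes in the cyclopropanation, because the three-atom tether C2–C3–C4 lets the carbene reach only the ipso/ortho bonds, and the seven-membered ring (C1, C5–C10) arises by ring expansion of the six-membered ring of 8. C5 is the only stereocentre that survives in 9, and its (R) configuration is decided by the arene face that the ligand-bound carbene attacks, that is by the chiral bis(oxazoline). The step needs attack at C1–C6 and not at C1–C10: C6 is unhindered and para to the donor oxygen on C9, whereas C10 lies next to the bulky OTBS group. It also needs cyclopropanation to win over aromatic substitution and over acid-induced collapse to a 2-tetralone, which is why a non-acidic cationic copper catalyst, slow addition and an acid-free work-up are used.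

Step 6
Reactants: 9 (8aR)-5-(tert-butyldimethylsilyloxy)-6-methyl-3,8a-dihydroazulen-1(2H)-one
Product: 10 (1R,8aR)-5-(tert-butyldimethylsilyloxy)-6-methyl-1-(propan-2-yl)-1,2,3,8a-tetrahydroazulen-1-ol (4R,5R in daucane numbering; isopropyl on the upper face, OH on the lower face)
Conditions: iPrMgCl, CeCl3 (dried), THF, −78 °C; pH 7 buffer
Reagents that add atoms: isopropylmagnesium chloride CC(C)[Mg]Cl (acting as dichloro(isopropyl)cerium CC(C)[Ce](Cl)Cl)
Why: Organocerium 1,2-addition to an enolisable ketone, in which the weakly basic reagent adds faster than it removes the acidic H5 and reaches C4=O from the convex upper face next to H5, because the lower face is covered by C6=C7 of the folded cycloheptatriene, which sets C4 (R) with isopropyl syn to H5.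

Step 7
Reactants: 10 tertiary alcohol
Product: 11 (4R,5R)-hydroxy dienone (C1=C10–C9=O enone, C6=C7 out of conjugation, C8–H, free C4–OH)
Conditions: TBAF, AcOH, THF, −78 to −20 °C; neutral work-up, used at once
Reagents that add atoms: none
Why: Fluoride cleaves the Si–O bond and the extended enolate is protonated kinetically at its α-carbon C8 (deconjugative protonation), so that C9=O appears in conjugation with C1=C10 only, C6=C7 stays where it is, and no acid stronger than acetic acid is needed.

Step 8
Reactants: 11 hydroxy dienone
Product: 13 trans-fused hydroxy silyl enol ether (1R,4R,5R; C1–CH3 on the lower face; C9(OTBS)=C10; C6=C7), via dilithium enolate-alkoxide 12 (not isolated)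
Conditions: Me2CuLi (3 equiv, from CuI (copper iodide) and MeLi), Et2O, −78 to −30 °C; TBSCl, DMPU, THF, −30 °C to rt; aq. NaHCO3
Reagents that add atoms: lithium dimethylcuprate [Li+].C[Cu-]C (from methyllithium [Li]C); tert-butyldimethylsilyl chloride CC(C)(C)[Si](C)(C)Cl
Why: Conjugate addition of lithium dimethylcuprate to a β,β-disubstituted cycloheptenone followed by O-silylation of the regiodefined enolate, in which the first equivalent turns the C4 hydroxyl into a lithium alkoxide that lies pseudoaxially on the lower face and can hold the cuprate cluster there while isopropyl and H5 crowd the upper face, so that methyl should enter anti to H5 and set C1 (R, trans fusion), and bulky TBSCl silylates the enolate oxygen but not the hindered tertiary alkoxide.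

Step 9
Reactants: 14 4-hydroxybenzoic acid
Product: 15 tert-butyldimethylsilyl 4-(tert-butyldimethylsilyloxy)benzoate
Conditions: TBSCl (2.5 equiv), imidazole, DMF, rt
Reagents that add atoms: tert-butyldimethylsilyl chloride CC(C)(C)[Si](C)(C)Cl
Why: Standard imidazole-promoted silylation protects the phenol and at the same time activates the acid as its silyl ester.

Step 10
Reactants: 15 tert-butyldimethylsilyl 4-(tert-butyldimethylsilyloxy)benzoate
Product: 16 4-(tert-butyldimethylsilyloxy)benzoyl chloride
Conditions: (COCl)2, DMF (cat.), CH2Cl2, 0 °C to rt; concentrate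
Reagents that add atoms: oxalyl chloride ClC(=O)C(Cl)=O
Why: Chloroiminium-mediated conversion of a silyl ester into the acid chloride proceeds under neutral conditions and leaves the aryl silyl ether in place.

Step 11
Reactants: 13 trans-fused hydroxy silyl enol ether; 16 4-(tert-butyldimethylsilyloxy)benzoyl chloride
Product: 18 C4 4-(tert-butyldimethylsilyloxy)benzoate of 13, via lithium alkoxide 17 (not isolated)
Conditions: n-BuLi (1.05 equiv), THF, −78 °C; 16, −78 °C to rt
Reagents that add atoms: n-butyllithium [Li]CCCC (lithium of 17)
Why: O-Acylation of a preformed lithium alkoxide with an aroyl chloride is the standard way to esterify a hindered tertiary alcohol, and it is safe here because the C9 carbonyl is masked as its silyl enol ether, so that the OH is the only acidic site and no stereocentre is touched.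

Step 12
Reactants: 18 bis-silylated ester
Product: 19 (1R,4R,5R)-keto ester with free phenol (C9=O, C10H2, C8–H, C6=C7)
Conditions: TBAF, AcOH, THF, 0 °C
Reagents that add atoms: none
Why: Buffered fluoride desilylation cleaves the aryl silyl ether and the silyl enol ether together, the enolate being protonated at C10, and the acetic acid buffer keeps the medium too weakly basic to move C6=C7 into conjugation or to attack the ester.

Step 13
Reactants: 19 keto ester
Product: 20 (1R,4R,5S,6R,7S)-6,7-epoxy ketone (epoxide oxygen on the upper face)
Conditions: mCPBA, NaHCO3, CH2Cl2, 0 °C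
Reagents that add atoms: 3-chloroperoxybenzoic acid OOC(=O)c1cccc(Cl)c1
Why: Prilezhaev epoxidation picks the only nucleophilic alkene, and the peracid should approach C6=C7 from the upper face next to H5, because the lower face is covered by the axial C1 methyl group and the C4 aroyloxy group, which places the C6–O bond syn to H5.

Step 14
Reactants: 20 6,7-epoxy ketone
Product: 21 (3R,3aS,4S,8aR)-4-hydroxy-6,8a-dimethyl-7-oxo-3-(propan-2-yl)-1,2,3,3a,4,7,8,8a-octahydroazulen-3-yl 4-hydroxybenzoate (1R,4R,5S,6S in daucane numbering; the target)
Conditions: DBU (2.5 equiv), CH2Cl2, 0 °C; pH 6 buffer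
Reagents that add atoms: none
Why: Base-induced E1cB opening of a β,γ-epoxy ketone, in which DBU removes H8 and the enolate expels the C7–O bond to give the C7=C8 enone while the C6–O bond stays intact, so that the configuration set in step 13 becomes (6S) of the target, and the mild amine base at 0 °C limits acyl migration from O4 to O6.

Compound list
1 | 3-hydroxy-4-methylbenzaldehyde | Cc1ccc(C=O)cc1O | starting material
2 | malonic acid | OC(=O)CC(O)=O | starting material
3 | (E)-3-(3-hydroxy-4-methylphenyl)prop-2-enoic acid | Cc1ccc(/C=C/C(O)=O)cc1O | intermediate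
4 | 3-(3-hydroxy-4-methylphenyl)propanoic acid | Cc1ccc(CCC(O)=O)cc1O | intermediate
5 | tert-butyldimethylsilyl 3-[3-(tert-butyldimethylsilyloxy)-4-methylphenyl]propanoate | Cc1ccc(CCC(=O)O[Si](C)(C)C(C)(C)C)cc1O[Si](C)(C)C(C)(C)C | intermediate
6 | 3-[3-(tert-butyldimethylsilyloxy)-4-methylphenyl]propanoyl chloride (not isolated) | Cc1ccc(CCC(Cl)=O)cc1O[Si](C)(C)C(C)(C)C | intermediate
7 | 1-diazo-4-[3-(tert-butyldimethylsilyloxy)-4-methylphenyl]butan-2-one | [N-]=[N+]=CC(=O)CCc1ccc(C)c(O[Si](C)(C)C(C)(C)C)c1 | intermediate
8 | norcaradiene tautomer of 9 (cyclopropane C1–C5–C6; not isolated) | O=C1CC[C@@]23C=C(O[Si](C)(C)C(C)(C)C)C(C)=C[C@@H]2[C@@H]13 | intermediate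
9 | (8aR)-5-(tert-butyldimethylsilyloxy)-6-methyl-3,8a-dihydroazulen-1(2H)-one | O=C1CCC2=CC(O[Si](C)(C)C(C)(C)C)=C(C)C=C[C@@H]12 | intermediate
10 | (1R,8aR)-5-(tert-butyldimethylsilyloxy)-6-methyl-1-(propan-2-yl)-1,2,3,8a-tetrahydroazulen-1-ol | CC(C)(C)[Si](C)(C)OC1=C(C)C=C[C@@H]2C(=C1)CC[C@@]2(O)C(C)C | intermediate
11 | (4R,5R)-hydroxy dienone, C1=C10–C9=O, C6=C7, C8 epimers | CC1C=C[C@@H]2C(=CC1=O)CC[C@@]2(O)C(C)C | intermediate
12 | dilithium C9 enolate / C4 alkoxide after methyl transfer (not isolated) | CC1C=C[C@@H]2[C@](C)(CC[C@@]2([O-])C(C)C)C=C1[O-].[Li+].[Li+] | intermediate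
13 | (1R,4R,5R)-trans-fused hydroxy silyl enol ether, C9(OTBS)=C10, C6=C7 | CC1C=C[C@@H]2[C@](C)(CC[C@@]2(O)C(C)C)C=C1O[Si](C)(C)C(C)(C)C | intermediate
14 | 4-hydroxybenzoic acid | OC(=O)c1ccc(O)cc1 | starting material
15 | tert-butyldimethylsilyl 4-(tert-butyldimethylsilyloxy)benzoate | CC(C)(C)[Si](C)(C)Oc1ccc(cc1)C(=O)O[Si](C)(C)C(C)(C)C | intermediate
16 | 4-(tert-butyldimethylsilyloxy)benzoyl chloride | CC(C)(C)[Si](C)(C)Oc1ccc(cc1)C(Cl)=O | intermediate
17 | lithium C4 alkoxide of 13 (not isolated) | CC1C=C[C@@H]2[C@](C)(CC[C@@]2([O-])C(C)C)C=C1O[Si](C)(C)C(C)(C)C.[Li+] | intermediate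
18 | C4 4-(tert-butyldimethylsilyloxy)benzoate of 13 | CC1C=C[C@@H]2[C@](C)(CC[C@@]2(OC(=O)c3ccc(O[Si](C)(C)C(C)(C)C)cc3)C(C)C)C=C1O[Si](C)(C)C(C)(C)C | intermediate
19 | (1R,4R,5R)-keto ester with free phenol, C6=C7 | CC1C=C[C@@H]2[C@](C)(CC[C@@]2(OC(=O)c3ccc(O)cc3)C(C)C)CC1=O | intermediate
20 | (1R,4R,5S,6R,7S)-6,7-epoxy ketone, oxygen on the upper face | CC1[C@@H]3O[C@@H]3[C@@H]2[C@](C)(CC[C@@]2(OC(=O)c4ccc(O)cc4)C(C)C)CC1=O | intermediate
21 | (3R,3aS,4S,8aR)-4-hydroxy-6,8a-dimethyl-7-oxo-3-(propan-2-yl)-1,2,3,3a,4,7,8,8a-octahydroazulen-3-yl 4-hydroxybenzoate | CC1=C[C@H](O)[C@@H]2[C@](C)(CC[C@@]2(OC(=O)c2ccc(O)cc2)C(C)C)CC1=O | target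

Total step count: 14. Longest linear sequence: 12 (steps 1–8 and 11–14).

Steps most likely to fail

**Step 5 (key step).**
- What may go wrong: weak face discrimination by the catalyst on a carbene that bears only hydrogen. The C5 configuration may also erode through enolisation of the product, and the carbene may be diverted into aromatic substitution.
- Fallback (resolution in place of asymmetric catalysis): it sets out from 7. Rh2(OAc)4 (0.5 mol %) in refluxing CH2Cl2, the most chemoselective catalyst for this ring expansion, should give the racemic azulenone F1. The organocerium addition of step 6 then gives the racemic alcohol, that is 10 together with its mirror image F2. The alcohol no longer has an acidic H5, so preparative chromatography on a chiral stationary phase separates the enantiomers. The route is rejoined at 10.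

**Step 8.**
- What may go wrong: entry of methyl from the upper face, which leads to a cis ring fusion. Proton abstraction at C8 or C5 by the cuprate or the alkoxide may also compete with addition.
- Fallback (directed cyclopropanation and reductive opening in place of conjugate addition): it sets out from 10.
  - A Simmons–Smith reaction (Et2Zn, CH2I2, CH2Cl2, −20 to 0 °C) is steered by the zinc alkoxide of the homoallylic C4 hydroxyl. It should place CH2 on the lower face of C1=C10 to give the cyclopropane F3.
  - TBAF/AcOH as in step 7 releases the cyclopropyl ketone F4.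
  - Li in NH3/THF with one equivalent of t-BuOH at −78 °C cleaves the exocyclic C10–CH2 bond, which overlaps best with the carbonyl π system. This leaves a methyl group on C1 and the same enolate-alkoxide 12.
  - After removal of NH3, 12 is silylated with TBSCl/DMPU. The route is rejoined at 13.

**Step 7.**
- What may go wrong: migration of C6=C7 into conjugation, either by protonation at C6 or by later prototropy. Exchange of the vinylogously acidic H5 is a further risk.
- Fallback (the conjugated isomer becomes the intended intermediate and C6 is oxidised through a dienol ether): it sets out from 10.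
  - HF·pyridine in THF at 0 °C to rt removes the silyl group under equilibrating conditions and should give the cross-conjugated dienone F5.
  - AlMe3 (excess, CH2Cl2, −78 °C to rt) forms the C4 aluminium alkoxide, which hands a methyl group to C1, the only β-carbon within its reach, from the lower face. This hydroxyl-directed conjugate methylation is known for 4-hydroxycyclohexa-2,5-dienones and should give the hydroxy enone F6.
  - TBSOTf/Et3N at −78 °C converts the enone into the extended silyl dienol ether F7.
  - n-BuLi and then 16, as in step 11, give the ester F8.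
  - mCPBA/NaHCO3 at −20 °C attacks the remote C6=C7 bond of the dienol ether from the upper face (vinylogous Rubottom oxidation) and gives the phenol-silylated target F9.
  - TBAF/AcOH frees the phenol. The route is rejoined at 21.

Further compounds
F1 | step 5 | racemic 5-(tert-butyldimethylsilyloxy)-6-methyl-3,8a-dihydroazulen-1(2H)-one | O=C1CCC2=CC(O[Si](C)(C)C(C)(C)C)=C(C)C=CC12
F2 | step 5 | mirror image of 10 (4S,5S) | CC(C)(C)[Si](C)(C)OC1=C(C)C=C[C@H]2C(=C1)CC[C@]2(O)C(C)C
F3 | step 8 | 10 with a CH2 bridge across C1–C10 on the lower face | CC(C)(C)[Si](C)(C)OC1=C(C)C=C[C@@H]2[C@]3(C[C@@H]13)CC[C@@]2(O)C(C)C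
F4 | step 8 | cyclopropyl ketone from F3 (C9=O, C6=C7, C8 epimers) | CC1C=C[C@@H]2[C@]3(C[C@H]3C1=O)CC[C@@]2(O)C(C)C
F5 | step 7 | (4R,5R)-cross-conjugated hydroxy dienone (C1=C10 and C7=C8 on C9=O) | CC1=CC[C@@H]2C(=CC1=O)CC[C@@]2(O)C(C)C
F6 | step 7 | (1R,4R,5R)-trans-fused hydroxy enone (C7=C8–C9=O, C6H2) | CC1=CC[C@@H]2[C@](C)(CC[C@@]2(O)C(C)C)CC1=O
F7 | step 7 | extended silyl dienol ether of F6 (C9(OTBS)=C8, C6=C7) | CC(C)(C)[Si](C)(C)OC1=C(C)C=C[C@@H]2[C@@](C)(C1)CC[C@@]2(O)C(C)C
F8 | step 7 | C4 4-(tert-butyldimethylsilyloxy)benzoate of F7 | CC(C)(C)[Si](C)(C)OC1=C(C)C=C[C@@H]2[C@@](C)(C1)CC[C@@]2(OC(=O)c3ccc(O[Si](C)(C)C(C)(C)C)cc3)C(C)C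
F9 | step 7 | 21 with the phenol as its TBS ether | CC1=C[C@H](O)[C@@H]2[C@](C)(CC[C@@]2(OC(=O)c3ccc(O[Si](C)(C)C(C)(C)C)cc3)C(C)C)CC1=O
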